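- Take the ratio of reagent to starting material in the flask, 0.900: reagent reacting one to one with starting material is the limiting reagent, so target stays at or under 90.0% of the charge.

| setting | red | grey | flask |
|---|---|---|---|
| starting material | 0.14 M | 0.22 M | 0.10 M |
| reagent | 0.090 M | 0.090 M | 0.0900 M |
| free catalyst | 5 mM | 5 mM | 5.0 mM |
| remark | run made earlier | run made earlier |  |
| time |  |  | 6.0 d |

- red (time / d: target / %, starting material / %): 0.250: 49.0, 50.8; 0.625: 58.8, 39.8; 1.25: 62.9, 38.3; 2.08: 61.9, 39.8; 3.00: 61.6, 39.2; 4.00: 63.1, 38.6
- grey (time / d: target / %, starting material / %): 0.250: 37.5, 63.2; 0.500: 38.6, 61.1; 0.833: 40.3, 61.3; 1.25: 40.3, 59.8; 2.00: 41.2, 61.6; 4.00: 39.3, 61.2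

(each reading ± 1 percentage point)

- how much target there is at 6.0 d, in percent of the starting material charged
- amount of target if the flask were left three thousand times as long, in percent of the starting material charged



- Estimate how far under that bound the flask stands from the shortfall: the mean of the last 4 target readings leaves 2.67 mM of reagent in the red run and 1.39 mM in the grey run, readings that carry their scatter.
- Write a and b for the charges of starting material and reagent, x for target, and form Q = x/((a−x)(b−x)): red reads 620 M⁻¹ and grey 483 M⁻¹.
- Carry their mean, 552 M⁻¹, as the plateau quotient.
- Solve Q(a−x)(b−x) = x for the smaller root in the flask: red's Q gives 82.4%, grey's 81.1%, and the mean 81.8%; treat these as estimates from two scattered plateaus, not as bounds.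
- Expect the same figure at both asked times, since the red run stood flat from 1.25 d, earlier than 6.0 d.
- Place the forecast, 82% and 82.5% for the long limit: its first value lies between the two estimates, on the ground that the shortfall “fits a reversible reaction”.

    reagent + free catalyst ⇌ catalyst intermediate A (K = 3.80 M⁻¹, k = 790 M⁻¹ h⁻¹)
    starting material + catalyst intermediate A ⇌ catalyst intermediate B (K = 24.0 M⁻¹, k = 210 M⁻¹ h⁻¹)
    catalyst intermediate B ⇌ free catalyst + target (K = 5.00 M, k = 57.0 h⁻¹)

- The flask gives 80.6% and 80.6%, 1.2 percentage points under the figure from 552 M⁻¹ and under the estimate from grey's Q, while the forecast holds within its margins. In this flask the backward turnover from catalyst intermediate A to reagent and free catalyst is 99% of the forward one, and 98% of that step's turnover lies behind it at 1.20 d. Target in the flask reads 80.6% at 3.00 d and 80.6% at 60.0 d. In the neighbour flask with 0.040 M of starting material, 552 M⁻¹ gives 96.6%, and that flask holds 95.8%.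

The data come from a simulation with constants of no real substance, noise included.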